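## Retrosynthetic overview

1. The seven-membered ring is opened at C9–C10 (last step): intramolecular Nozaki–Hiyama–Kishi addition of a 2-iodoalkene to the C9 aldehyde, held as a γ-lactol, gives C9–OH next to C10=CH2 directly.
2. Key disconnection C6–C7: the 1,4-dioxygen pattern O–C6···C9–O is made with a homoenolate (d3) reagent. A lithiated, then titanated allyl carbamate attacks the C6 aldehyde through its γ-carbon (C7); C9 arrives as a Z-enol carbamate and C6/C7 are set together.
3. Fragment 1 (C1–C6, C10, C18, C20) from cyclopent-2-enone: asymmetric conjugate addition of a 1-silylvinyl group (C1), orthoformate trapping (C5, C6), enol triflate/methyl coupling (C4–Me, C3=C4), Si→I exchange.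
4. Fragment 2 (C7–C9, C11–C17, C19): Brown syn-crotylation of 4-methylpent-4-enal (C11, C12), silylation, cross-metathesis with allyl carbamate.
5. Ring order: the five-membered ring is present from the first step; the seven-membered ring is closed in the last step.

Atom labels: ring fusion C1/C5, C3=C4(Me), C6–OH, C7 (side chain), C8H2, C9–OH, C10=C18H2, C11 (Me), C12 (OAc), C13–C17 isohexenyl end. The target is 1R,5S,6R,7S,9R,11S,12S (trans ring fusion; C6–OH cis to the C7 side chain; C9–OH trans to it).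

Assumption: the hand of the sparteine (step 11) is assigned from the accepted transition-state models for this reaction class, not from data on these exact substrates, while the sense of induction of the phosphoramidite ligand (step 1) is to be established on the first run; both antipodes of each are commercial.

## Route

Step 1
Reactants: 1 cyclopent-2-en-1-one; 2 ethynyltrimethylsilane
Product: 5 trimethyl({(3R)-3-[1-(trimethylsilyl)ethenyl]cyclopent-1-en-1-yl}oxy)silane, via vinylalane 3 (not isolated), via aluminium enolate 4 (not isolated)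
Conditions: 2, i-Bu2AlH, hexane/THF (5:1), 55 °C; then 1, CuBr·SMe2 (2 mol %), BINOL bis(1-phenylethyl)amine phosphoramidite (4 mol %; Feringa's unlike diastereomer, as the antipode that gives (R)-5), Et2O, −30 °C; then Me3SiOTf, −30 to 0 °C
Reagents that add atoms: trimethylsilyl trifluoromethanesulfonate, C[Si](C)(C)OS(=O)(=O)C(F)(F)F
Why: Hydroalumination puts aluminium on the silicon-bearing alkyne carbon, the copper–phosphoramidite-catalysed asymmetric conjugate addition transfers the alkenyl group (in preference to isobutyl) to set C1 as R by ligand control, and O-silylation of the aluminium enolate locks the enolate between C4 and C5 for the next step.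

Step 2
Reactants: 5 silyl enol ether
Product: 6 (2R,3R)-2-(dimethoxymethyl)-3-[1-(trimethylsilyl)ethenyl]cyclopentan-1-one
Conditions: HC(OMe)3, Me3SiOTf (5 mol %), CH2Cl2, −78 °C
Reagents that add atoms: trimethyl orthoformate, COC(OC)OC
Why: Mukaiyama-type addition of the regiodefined silyl enol ether to the dimethoxycarbenium ion occurs anti to the C1 substituent and gives the thermodynamically preferred trans keto acetal, so C5 is set relative to C1 and C6 enters at the aldehyde oxidation level.

Step 3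
Reactants: 6 trans keto acetal
Product: 7 (4R,5S)-5-(dimethoxymethyl)-4-[1-(trimethylsilyl)ethenyl]cyclopent-1-en-1-yl trifluoromethanesulfonate
Conditions: KN(SiMe3)2, THF, −78 °C; then PhNTf2, −78 to 0 °C
Reagents that add atoms: N-phenylbis(trifluoromethanesulfonimide), O=S(=O)(N(c1ccccc1)S(=O)(=O)C(F)(F)F)C(F)(F)F
Why: Kinetic deprotonation at the unhindered C3 methylene followed by O-triflation gives the less substituted enol triflate and leaves the C5 stereocentre untouched.

Step 4
Reactants: 7 enol triflate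
Product: 8 {1-[(1R,2S)-2-(dimethoxymethyl)-3-methylcyclopent-3-en-1-yl]ethenyl}trimethylsilane
Conditions: MeMgBr, Fe(acac)3 (5 mol %), THF/NMP, −30 to 0 °C
Reagents that add atoms: methylmagnesium bromide, C[Mg]Br
Why: Iron-catalysed Kumada-type cross-coupling of the alkenyl triflate installs the C4 methyl group with the C3=C4 double bond already in place, while acetal and vinylsilane are inert.

Step 5
Reactants: 8 vinylsilane acetal
Product: 10 (1S,5R)-5-(1-iodoethenyl)-2-methylcyclopent-2-ene-1-carbaldehyde, via iodoalkene acetal 9 (not isolated)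
Conditions: NIS, MeCN/ClCH2CN (4:1), 0 °C; then 1 M HCl, THF, 0 °C
Reagents that add atoms: N-iodosuccinimide, O=C1CCC(=O)N1I; water, O
Why: Electrophilic ipso-iododesilylation (β-silicon effect) converts the 1-silylalkene into the 2-iodoalkene faster than NIS engages the ring alkene, and brief cold aqueous acid then unmasks the aldehyde without epimerising or conjugating the β,γ-unsaturated C5 centre.

Step 6
Reactants: 11 2-methylprop-2-en-1-ol
Product: 13 4-methylpent-4-enal, via methallyl vinyl ether 12 (not isolated)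
Conditions: EtOCH=CH2 (excess), Hg(OAc)2 (5 mol %), reflux; evaporate; then 150 °C, sealed tube
Reagents that add atoms: ethyl vinyl ether, C=COCC
Why: Mercury-catalysed transvinylation gives the allyl vinyl ether, which undergoes the aliphatic Claisen [3,3] rearrangement on heating to the γ,δ-unsaturated aldehyde.

Step 7
Reactants: 13 4-methylpent-4-enal; 14 (Z)-but-2-ene
Product: 18 (3S,4S)-3,7-dimethylocta-1,7-dien-4-ol, via crotylpotassium 15 (not isolated), via crotylborane 16 (not isolated), via borinate 17 (not isolated)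
Conditions: t-BuOK, n-BuLi, 14, THF, −78 to −45 °C; (+)-Ipc2BOMe, −78 °C; BF3·OEt2; 13, −78 °C; then NaOH, H2O2, 0 °C to rt
Reagents that add atoms: none
Why: Brown crotylboration, in which the (Z)-crotylborane carrying isopinocampheyl groups from (−)-α-pinene adds through a chair Zimmerman–Traxler transition state to the Re face of the aldehyde and gives the syn homoallylic alcohol with C11 S and C12 S.

Step 8
Reactants: 18 syn homoallylic alcohol
Product: 19 tert-butyl{[(3S,4S)-3,7-dimethylocta-1,7-dien-4-yl]oxy}diphenylsilane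
Conditions: t-BuPh2SiCl, imidazole, DMF, rt
Reagents that add atoms: tert-butyl(chloro)diphenylsilane, CC(C)(C)[Si](Cl)(c1ccccc1)c1ccccc1
Why: Standard silylation, chosen because this silyl ether (unlike the acetate) survives s-BuLi and the later acidic methanolysis and so keeps the C12 oxygen out of any acetal formation.

Step 9
Reactants: 20 prop-2-en-1-ol
Product: 21 prop-2-en-1-yl N,N-diisopropylcarbamate
Conditions: i-Pr2NCOCl, pyridine, 90 °C
Reagents that add atoms: N,N-diisopropylcarbamoyl chloride, CC(C)N(C(C)C)C(=O)Cl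
Why: O-Carbamoylation gives the hindered carbamate that resists nucleophilic attack and later directs α-lithiation.

Step 10
Reactants: 19 silyl ether; 21 allyl carbamate
Product: 22 (2E,4S,5S)-5-[(tert-butyldiphenylsilyl)oxy]-4,8-dimethylnona-2,8-dien-1-yl N,N-diisopropylcarbamate
Conditions: 21 (3 equiv), second-generation Hoveyda–Grubbs catalyst RuCl2(H2IMes)(=CH-C6H4-2-Oi-Pr) (5 mol %), CH2Cl2, 40 °C
Reagents that add atoms: none
Why: Olefin cross-metathesis between the monosubstituted alkene of 19 and excess allyl carbamate gives the E-alkene (needed for the anti outcome of step 11) under thermodynamic control, while the 1,1-disubstituted isopropenyl group is essentially unreactive.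

Step 11
Reactants: 22 allyl carbamate (fragment 2); 10 aldehyde (fragment 1)
Product: 25 (1Z,3S,4R)-4-hydroxy-4-[(1S,5R)-5-(1-iodoethenyl)-2-methylcyclopent-2-en-1-yl]-3-{(2S,3S)-3-[(tert-butyldiphenylsilyl)oxy]-6-methylhept-6-en-2-yl}but-1-en-1-yl N,N-diisopropylcarbamate, via lithiated carbamate 23 (not isolated), via allyltitanium 24 (not isolated)
Conditions: s-BuLi (1.05 equiv), (+)-sparteine, toluene, −78 °C; Ti(Oi-Pr)4, −78 °C; then 10, −78 to −40 °C
Reagents that add atoms: none
Why: Hoppe homoaldol reaction, in which carbamate-directed, (+)-sparteine-controlled α-lithiation gives a configurationally defined d3 (homoenolate) reagent, Li→Ti exchange occurs with inversion, and the E-allyltitanium adds through its γ-carbon C7 to the aldehyde in a closed chair transition state (metal and aldehyde on the same face, carbamate oxygen axial), so the anti pair C6 R/C7 S and the Z-enol carbamate (latent C9 aldehyde) are formed in one step from two carbons that are both electrophilic in ordinary carbonyl chemistry, with the reagent's facial bias reinforced by the C11 centre (attack anti to the C12 branch) and by Felkin–Anh addition to 10 anti to its C1 branch.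

Step 12
Reactants: 25 homoaldol adduct
Product: 26 tert-butyl{[(2S,3S)-2-{(2R,3S)-2-[(1S,5R)-5-(1-iodoethenyl)-2-methylcyclopent-2-en-1-yl]-5-methoxyoxolan-3-yl}-6-methylhept-6-en-3-yl]oxy}diphenylsilane
Conditions: MeOH, Hg(OAc)2 (10 mol %), MeSO3H (1.5 equiv), 0 °C to rt
Reagents that add atoms: methanol, CO
Why: Mercury-catalysed, acid-promoted methanolysis of the enol carbamate (oxymercuration, protodemercuration, loss of the carbamate as CO2 and amine) with capture by the C6 hydroxyl gives the 2-methoxyoxolane, which masks C6–OH and the C9 aldehyde together while the silyl ether keeps C12–O from closing a bicyclic acetal.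

Step 13
Reactants: 26 methyl acetal silyl ether
Product: 28 (2S,3S)-2-{(2R,3S)-2-[(1S,5R)-5-(1-iodoethenyl)-2-methylcyclopent-2-en-1-yl]-5-methoxyoxolan-3-yl}-6-methylhept-6-en-3-yl acetate, via alcohol 27 (not isolated)
Conditions: Bu4NF, THF, rt to 40 °C; then Ac2O, pyridine, DMAP (cat.), 0 °C
Reagents that add atoms: acetic anhydride, CC(=O)OC(C)=O
Why: Fluoride removes the silyl group under non-acidic conditions that leave the methyl acetal untouched, and the only free hydroxyl (C12) is then acetylated in the same flask.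

Step 14
Reactants: 28 methyl acetal acetate
Product: 29 (2S,3S)-2-{(2R,3S)-5-hydroxy-2-[(1S,5R)-5-(1-iodoethenyl)-2-methylcyclopent-2-en-1-yl]oxolan-3-yl}-6-methylhept-6-en-3-yl acetate
Conditions: AcOH/THF/H2O (3:1:1), 40 °C
Reagents that add atoms: water, O
Why: Mild aqueous acid hydrolyses the anomeric methyl acetal to the γ-lactol (ring-chain tautomer of the C9 aldehyde) without touching the acetate, and with C12 acylated no bicyclic acetal can form.

Step 15
Reactants: 29 γ-lactol
Product: 31 (2S,3S)-2-[(3aS,4R,5S,7R,8aR)-4,7-dihydroxy-3-methyl-8-methylidene-1,3a,4,5,6,7,8,8a-octahydroazulen-5-yl]-6-methylhept-6-en-3-yl acetate, via alkenylchromium aldehyde 30 (not isolated)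
Conditions: CrCl2 (8 equiv), NiCl2 (2 mol %), DMSO/THF (3:1), 5 mM, rt
Reagents that add atoms: none
Why: Intramolecular Nozaki–Hiyama–Kishi reaction, in which nickel-catalysed formation of the alkenylchromium (trivalent chromium) from the 2-iodoalkene and its addition to the aldehyde tautomer of the lactol closes the seven-membered ring and gives the C9 alcohol next to the exocyclic methylene directly, the chromium-bound oxygen taking the pseudo-axial position that avoids allylic strain with C18H2 while the C7 side chain stays pseudo-equatorial, which is expected to place the C9 hydroxyl trans to the side chain (9R), with free hydroxyls and the acetate tolerated.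

## Compound list

1 | cyclopent-2-en-1-one | O=C1C=CCC1 | starting material
2 | ethynyltrimethylsilane | C#C[Si](C)(C)C | starting material
3 | diisobutyl[1-(trimethylsilyl)ethenyl]alumane | C=C([Si](C)(C)C)[Al](CC(C)C)CC(C)C | intermediate
4 | diisobutylaluminium (3R)-3-[1-(trimethylsilyl)ethenyl]cyclopent-1-en-1-olate | C=C([Si](C)(C)C)[C@@H]1CCC(O[Al](CC(C)C)CC(C)C)=C1 | intermediate
5 | trimethyl({(3R)-3-[1-(trimethylsilyl)ethenyl]cyclopent-1-en-1-yl}oxy)silane | C=C([Si](C)(C)C)[C@@H]1CCC(O[Si](C)(C)C)=C1 | intermediate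
6 | (2R,3R)-2-(dimethoxymethyl)-3-[1-(trimethylsilyl)ethenyl]cyclopentan-1-one (2,3-trans) | C=C([Si](C)(C)C)[C@@H]1CCC(=O)[C@H]1C(OC)OC | intermediate
7 | (4R,5S)-5-(dimethoxymethyl)-4-[1-(trimethylsilyl)ethenyl]cyclopent-1-en-1-yl trifluoromethanesulfonate | C=C([Si](C)(C)C)[C@@H]1CC=C(OS(=O)(=O)C(F)(F)F)[C@H]1C(OC)OC | intermediate
8 | {1-[(1R,2S)-2-(dimethoxymethyl)-3-methylcyclopent-3-en-1-yl]ethenyl}trimethylsilane | C=C([Si](C)(C)C)[C@@H]1CC=C(C)[C@H]1C(OC)OC | intermediate
9 | (4R,5S)-5-(dimethoxymethyl)-4-(1-iodoethenyl)-1-methylcyclopent-1-ene | C=C(I)[C@@H]1CC=C(C)[C@H]1C(OC)OC | intermediate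
10 | (1S,5R)-5-(1-iodoethenyl)-2-methylcyclopent-2-ene-1-carbaldehyde (fragment 1, trans) | C=C(I)[C@@H]1CC=C(C)[C@H]1C=O | intermediate
11 | 2-methylprop-2-en-1-ol | C=C(C)CO | starting material
12 | 3-(ethenyloxy)-2-methylprop-1-ene | C=C(C)COC=C | intermediate
13 | 4-methylpent-4-enal | C=C(C)CCC=O | intermediate
14 | (Z)-but-2-ene | C/C=C\C | starting material
15 | (Z)-but-2-en-1-ylpotassium | C/C=C\C[K] | intermediate
16 | (Z)-but-2-en-1-ylbis(isopinocampheyl)borane, isopinocampheyl groups from (−)-α-pinene | C/C=C\CB([C@H]1C[C@H]2C[C@@H]([C@@H]1C)C2(C)C)[C@H]1C[C@H]2C[C@@H]([C@@H]1C)C2(C)C | intermediate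
17 | (3S,4S)-3,7-dimethylocta-1,7-dien-4-yl bis(isopinocampheyl)borinate | C=C(C)CC[C@H](OB([C@H]1C[C@H]2C[C@@H]([C@@H]1C)C2(C)C)[C@H]1C[C@H]2C[C@@H]([C@@H]1C)C2(C)C)[C@@H](C)C=C | intermediate
18 | (3S,4S)-3,7-dimethylocta-1,7-dien-4-ol (syn) | C=C(C)CC[C@H](O)[C@@H](C)C=C | intermediate
19 | tert-butyl{[(3S,4S)-3,7-dimethylocta-1,7-dien-4-yl]oxy}diphenylsilane | C=C(C)CC[C@H](O[Si](c1ccccc1)(c1ccccc1)C(C)(C)C)[C@@H](C)C=C | intermediate
20 | prop-2-en-1-ol | C=CCO | starting material
21 | prop-2-en-1-yl N,N-diisopropylcarbamate | C=CCOC(=O)N(C(C)C)C(C)C | intermediate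
22 | (2E,4S,5S)-5-[(tert-butyldiphenylsilyl)oxy]-4,8-dimethylnona-2,8-dien-1-yl N,N-diisopropylcarbamate (fragment 2) | C=C(C)CC[C@H](O[Si](c1ccccc1)(c1ccccc1)C(C)(C)C)[C@@H](C)/C=C/COC(=O)N(C(C)C)C(C)C | intermediate
23 | (1R,2E,4S,5S)-1-lithio derivative of 22, as its (+)-sparteine complex (diamine not drawn) | C=C(C)CC[C@H](O[Si](c1ccccc1)(c1ccccc1)C(C)(C)C)[C@@H](C)/C=C/[C@@H]([Li])OC(=O)N(C(C)C)C(C)C | intermediate
24 | (1S,2E,4S,5S)-1-(triisopropoxytitanio) derivative of 22 | C=C(C)CC[C@H](O[Si](c1ccccc1)(c1ccccc1)C(C)(C)C)[C@@H](C)/C=C/[C@H]([Ti](OC(C)C)(OC(C)C)OC(C)C)OC(=O)N(C(C)C)C(C)C | intermediate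
25 | (1Z,3S,4R)-4-hydroxy-4-[(1S,5R)-5-(1-iodoethenyl)-2-methylcyclopent-2-en-1-yl]-3-{(2S,3S)-3-[(tert-butyldiphenylsilyl)oxy]-6-methylhept-6-en-2-yl}but-1-en-1-yl N,N-diisopropylcarbamate | C=C(C)CC[C@H](O[Si](c1ccccc1)(c1ccccc1)C(C)(C)C)[C@@H](C)[C@H](/C=C\OC(=O)N(C(C)C)C(C)C)[C@@H](O)[C@@H]1C(C)=CC[C@H]1C(I)=C | intermediate
26 | tert-butyl{[(2S,3S)-2-{(2R,3S)-2-[(1S,5R)-5-(1-iodoethenyl)-2-methylcyclopent-2-en-1-yl]-5-methoxyoxolan-3-yl}-6-methylhept-6-en-3-yl]oxy}diphenylsilane (both anomers) | C=C(C)CC[C@H](O[Si](c1ccccc1)(c1ccccc1)C(C)(C)C)[C@@H](C)[C@@H]1CC(OC)O[C@H]1[C@@H]1C(C)=CC[C@H]1C(I)=C | intermediate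
27 | (2S,3S)-2-{(2R,3S)-2-[(1S,5R)-5-(1-iodoethenyl)-2-methylcyclopent-2-en-1-yl]-5-methoxyoxolan-3-yl}-6-methylhept-6-en-3-ol | C=C(C)CC[C@H](O)[C@@H](C)[C@@H]1CC(OC)O[C@H]1[C@@H]1C(C)=CC[C@H]1C(I)=C | intermediate
28 | (2S,3S)-2-{(2R,3S)-2-[(1S,5R)-5-(1-iodoethenyl)-2-methylcyclopent-2-en-1-yl]-5-methoxyoxolan-3-yl}-6-methylhept-6-en-3-yl acetate | C=C(C)CC[C@H](OC(C)=O)[C@@H](C)[C@@H]1CC(OC)O[C@H]1[C@@H]1C(C)=CC[C@H]1C(I)=C | intermediate
29 | (2S,3S)-2-{(2R,3S)-5-hydroxy-2-[(1S,5R)-5-(1-iodoethenyl)-2-methylcyclopent-2-en-1-yl]oxolan-3-yl}-6-methylhept-6-en-3-yl acetate (lactol, both anomers) | C=C(C)CC[C@H](OC(C)=O)[C@@H](C)[C@@H]1CC(O)O[C@H]1[C@@H]1C(C)=CC[C@H]1C(I)=C | intermediate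
30 | open-chain hydroxy aldehyde tautomer of 29 with C10–CrCl2 in place of C10–I (C1 R, C5 S, C6 R, C7 S, C11 S, C12 S) | C=C(C)CC[C@H](OC(C)=O)[C@@H](C)[C@H](CC=O)[C@@H](O)[C@@H]1C(C)=CC[C@H]1C(=C)[Cr](Cl)Cl | intermediate
31 | (2S,3S)-2-[(3aS,4R,5S,7R,8aR)-4,7-dihydroxy-3-methyl-8-methylidene-1,3a,4,5,6,7,8,8a-octahydroazulen-5-yl]-6-methylhept-6-en-3-yl acetate | C=C(C)CC[C@H](OC(C)=O)[C@@H](C)[C@@H]1C[C@@H](O)C(=C)[C@@H]2CC=C(C)[C@H]2[C@@H]1O | target

## Step count and risks

Total step count: 15. Longest linear sequence: 10 (steps 1–5, then 11–15).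

Three steps most likely to fail:

**Step 11 (key homoaldol coupling).** The level and sense of diamine control on a γ-branched, already chiral carbamate are not tabulated; any Z-alkene in 22 gives the syn adduct; and aldehyde 10 is enolisable. Fallback: it sets out from 19 (with 10) and comes back at 26. Cross-metathesis of 19 with methyl acrylate (same ruthenium catalyst) gives methyl (2E,4S,5S)-5-silyloxy-4,8-dimethylnona-2,8-dienoate F1. SmI2 (2.5 equiv) and t-BuOH in THF at −78 °C then turn aldehyde 10 into its ketyl, which adds as a carbonyl-carbon donor to the β-carbon of F1 and lactonises to the 4,5-trans γ-lactone F2. Here the C6/C7 sense rests on Felkin control from C5 and on the C11 centre rather than on a chiral reagent, and the diastereomers are separated. i-Bu2AlH at −78 °C reduces F2 to the lactol F3, and MeOH with pyridinium p-toluenesulfonate gives 26.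

**Step 15 (ring closure).** The γ-lactol must open to the aldehyde under the chromium conditions, and the C9 configuration rests on substrate control that is argued, not demonstrated. Fallback: it sets out from 29 and comes back at 31. The cyclisation is accepted as it falls, giving the C9 epimer F4 or a mixture with 31. MnO2 oxidises only the allylic C9 alcohol to the α-methylene ketone F5. Reduction with (S)-2-methyl-CBS-oxazaborolidine and catecholborane at −78 °C then sets C9 by reagent control (alkenyl as the large group gives 9R) and delivers 31.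

**Step 1 (asymmetric conjugate addition with enolate trapping).** A bulky 1-silylvinyl group on unsubstituted cyclopentenone may give modest enantioselectivity. Any minor enantiomer of 10 is removed later as a diastereomer after step 11, but yield is lost. Fallback: it sets out from 1 and comes back at 5. Commercial (1-bromoethenyl)trimethylsilane and Mg give the Grignard reagent F6, and ClTi(Oi-Pr)3 converts it into the vinyltitanium F7. Rhodium-catalysed 1,4-addition to 1 with [Rh(OH)((R)-binap)]2 (3 mol % Rh) in THF at 20 °C gives the titanium enolate F8, which Me3SiCl silylates to 5.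

Further compounds
F1 | step 11 | methyl (2E,4S,5S)-5-[(tert-butyldiphenylsilyl)oxy]-4,8-dimethylnona-2,8-dienoate | C=C(C)CC[C@H](O[Si](c1ccccc1)(c1ccccc1)C(C)(C)C)[C@@H](C)/C=C/C(=O)OC
F2 | step 11 | (4S,5R)-4-{(2S,3S)-3-[(tert-butyldiphenylsilyl)oxy]-6-methylhept-6-en-2-yl}-5-[(1S,5R)-5-(1-iodoethenyl)-2-methylcyclopent-2-en-1-yl]oxolan-2-one | C=C(C)CC[C@H](O[Si](c1ccccc1)(c1ccccc1)C(C)(C)C)[C@@H](C)[C@@H]1CC(=O)O[C@H]1[C@@H]1C(C)=CC[C@H]1C(I)=C
F3 | step 11 | (4S,5R)-4-{(2S,3S)-3-[(tert-butyldiphenylsilyl)oxy]-6-methylhept-6-en-2-yl}-5-[(1S,5R)-5-(1-iodoethenyl)-2-methylcyclopent-2-en-1-yl]oxolan-2-ol (both anomers) | C=C(C)CC[C@H](O[Si](c1ccccc1)(c1ccccc1)C(C)(C)C)[C@@H](C)[C@@H]1CC(O)O[C@H]1[C@@H]1C(C)=CC[C@H]1C(I)=C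
F4 | step 15 | (2S,3S)-2-[(3aS,4R,5S,7S,8aR)-4,7-dihydroxy-3-methyl-8-methylidene-1,3a,4,5,6,7,8,8a-octahydroazulen-5-yl]-6-methylhept-6-en-3-yl acetate (C9 epimer of 31) | C=C(C)CC[C@H](OC(C)=O)[C@@H](C)[C@@H]1C[C@H](O)C(=C)[C@@H]2CC=C(C)[C@H]2[C@@H]1O
F5 | step 15 | (2S,3S)-2-[(3aS,4R,5S,8aR)-4-hydroxy-3-methyl-8-methylidene-7-oxo-1,3a,4,5,6,7,8,8a-octahydroazulen-5-yl]-6-methylhept-6-en-3-yl acetate | C=C(C)CC[C@H](OC(C)=O)[C@@H](C)[C@@H]1CC(=O)C(=C)[C@@H]2CC=C(C)[C@H]2[C@@H]1O
F6 | step 1 | bromo[1-(trimethylsilyl)ethenyl]magnesium | C=C([Mg]Br)[Si](C)(C)C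
F7 | step 1 | triisopropoxy[1-(trimethylsilyl)ethenyl]titanium | C=C([Si](C)(C)C)[Ti](OC(C)C)(OC(C)C)OC(C)C
F8 | step 1 | triisopropoxytitanium (3R)-3-[1-(trimethylsilyl)ethenyl]cyclopent-1-en-1-olate | C=C([Si](C)(C)C)[C@@H]1CCC(O[Ti](OC(C)C)(OC(C)C)OC(C)C)=C1
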